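The plan cuts ring B′ of the right bicycle at C5′–C10′ and C8′–C9′. One intramolecular Diels–Alder reaction of an acyclic (S)-6-silyloxy trienoate, whose (E)-enoate is linked through the C1′–C4′ chain (oxygenated C3′, gem-dimethyl C4′) to a (Z)-2-silyloxydiene, closes rings A′ and B′ together and installs the trans fusion, the angular methyl and the C9′ one-carbon arm. Because rings A/B of the left half carry the same skeleton and the same configuration at C3, C5, C9 and C10, this one adduct feeds both halves: its C7 ketone is removed on the right and turned into the C7=C8 alkene on the left, and the halves are joined at C11–C12.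

Key step: step 5

Remarks
- Locants: left bicycle C1–C10 with C11 on C9; right bicycle C1′–C10′ with C12 on C9′. Bicyclic intermediates are named as decalins (decahydronaphthalenes) with these locants; β is the face of the C10 methyl. In the left-half series the carbon on C9 is C11.
- Abbreviations: TBS = tert-butyldimethylsilyl, Tf = trifluoromethanesulfonyl, Ts = 4-toluenesulfonyl, PT = 1-phenyl-1H-tetrazol-5-yl.
- Assumption: the (S)-SEGPHOS iridium complex is taken to give the (S)-carbinol in step 2; if its sense proves opposite, the (R)-ligand is used with no other change.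

Step 1
Reactants: 1 methyl geranate
Product: 3 methyl (2E)-3-methyl-6-oxohex-2-enoate, via ozonide 2 (not isolated)
Conditions: O3 (1 equiv), CH2Cl2, −78 °C; then Me2S, −78 °C → rt
Reagents that add atoms: ozone, O=[O+][O-]
Why: Ozonolysis with reductive work-up cleaves the electron-rich trisubstituted alkene far faster than the conjugated, electron-poor enoate, so one equivalent of ozone should give the aldehyde ester; no stereocentre is involved.

Step 2
Reactants: 3 methyl (2E)-3-methyl-6-oxohex-2-enoate; 4 3-methylbuta-1,2-diene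
Product: 5 methyl (2E,6S)-6-hydroxy-3,7,7-trimethylnona-2,8-dienoate
Conditions: preformed π-allyl iridium C,O-benzoate complex from [Ir(cod)Cl]2, (S)-SEGPHOS, 3-nitrobenzoic acid and allyl acetate (5 mol %), i-PrOH (2 equiv), toluene, 50 °C
Reagents that add atoms: none
Why: In this iridium-catalysed transfer-hydrogenative reverse prenylation (Krische-type carbonyl allylation) the iridium hydride formed from i-PrOH adds to the allene, and the resulting 1,1-dimethylallyl complex of trivalent iridium delivers its substituted terminus to the aldehyde through a closed chair transition state in which the chiral bisphosphine selects the aldehyde face and sets C3′ as (S).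

Step 3
Reactants: 5 methyl (2E,6S)-6-hydroxy-3,7,7-trimethylnona-2,8-dienoate; 6 pent-1-en-3-one
Product: 7 methyl (2E,6S,8E)-6-hydroxy-3,7,7-trimethyl-10-oxododeca-2,8-dienoate
Conditions: second-generation Hoveyda–Grubbs catalyst, RuCl2(H2IMes)(=CH-C6H4-2-O-i-Pr) (2 × 5 mol %), 6 (5 equiv), toluene, 70 °C, argon purge
Reagents that add atoms: none
Why: Olefin cross-metathesis between the terminal vinyl group and the slowly homodimerising enone should give the (E)-enone under thermodynamic control, the free carbinol keeping the neopentyl-type olefin as accessible as possible and the trisubstituted enoate being inert to the catalyst.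

Step 4
Reactants: 7 methyl (2E,6S,8E)-6-hydroxy-3,7,7-trimethyl-10-oxododeca-2,8-dienoate
Product: 8 methyl (2E,6S,8E,10Z)-6,10-bis(TBSO)-3,7,7-trimethyldodeca-2,8,10-trienoate
Conditions: TBSOTf (2.6 equiv), Et3N (4 equiv), CH2Cl2, −78 → 0 °C; filtration through Et3N-deactivated silica
Reagents that add atoms: tert-butyldimethylsilyl trifluoromethanesulfonate, CC(C)(C)[Si](C)(C)OS(=O)(=O)C(F)(F)F
Why: The silyl triflate silylates the hindered carbinol and, through the O-silyl oxocarbenium ion of the ethyl ketone, gives on deprotonation at C8′ the cross-conjugated (Z)-silyl dienol ether with the methyl anti to the vinyl group (soft enolisation), C8′ being the only enolisable position because C4′ is quaternary and the ester does not enolise under these conditions.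

Step 5
Reactants: 8 methyl (2E,6S,8E,10Z)-6,10-bis(TBSO)-3,7,7-trimethyldodeca-2,8,10-trienoate
Product: 9 methyl 3β,7-bis(TBSO)-4,4,8β,10β-tetramethyl-5α-decal-6-ene-9β-carboxylate
Conditions: toluene (0.01 M), BHT (0.1 equiv), base-washed sealed tube, 170–180 °C
Reagents that add atoms: none
Why: On heating, the (E)-enoate C9′=C10′ adds suprafacially across the s-cis diene C5′=C6′–C7′=C8′ in a concerted, asynchronous [4+2] cycloaddition (intramolecular Diels–Alder reaction); the closest known reaction type is the thermal cyclisation of 1,7,9-decatrienoates carrying a 2-silyloxydiene to trans-decalins with an angular methyl. Ring B′ is the six-membered cycloadduct ring that holds both new bonds (C5′–C10′ and C8′–C9′), and ring A′ closes in the same event as the fused six-membered carbocycle spanned by the four-carbon tether C1′–C4′ in a chair-like arrangement. Of the four new stereocentres, C5′ and C10′ (trans fusion) follow from the transition state with the tether exo and the C10′ methyl and ester endo, C9′ (β ester, cis to the angular methyl) from the E geometry of the enoate, C8′ (β methyl, inverted in step 6) from the Z geometry of the dienol ether, and the absolute sense of all four from C3′, whose silyloxy group sits equatorial on the chair tether and so fixes the diene face. Only the trans fusion and the C3′/C10′ relationship cannot be repaired later, because C8′ and C9′ are epimerisable next to carbonyl groups; the (E)-C5′=C6′ bond and the all-staggered chair tether with equatorial C3′–OTBS are what should favour them. The tether overrides the usual para orientation of 2-silyloxydienes (the donor end C8′ meets the enoate α-carbon), so the reaction is run thermally and without Lewis acid, which would only open Mukaiyama-type ionic pathways that cannot close these rings.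

Step 6
Reactants: 9 methyl 3β,7-bis(TBSO)-4,4,8β,10β-tetramethyl-5α-decal-6-ene-9β-carboxylate
Product: 11 methyl 3β-(TBSO)-4,4,8α,10β-tetramethyl-7-oxo-5α-decalin-9β-carboxylate, via 8β-methyl ketone 10 (not isolated)
Conditions: NaOMe (0.5 equiv), MeOH–THF, rt → 40 °C; aq. NH4Cl
Reagents that add atoms: none
Why: Methoxide cleaves the enol silyl ether while the hindered C3 alkyl silyl ether survives, and the liberated ketone equilibrates through its C7=C8 enolate so that the C8 methyl leaves the axial position syn to the C10 methyl for the equatorial 8α position while the C9 ester stays equatorial (base-mediated epimerisation under thermodynamic control, into which any C8 or C9 epimer from step 5 converges).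

Step 7
Reactants: 11 methyl 3β-(TBSO)-4,4,8α,10β-tetramethyl-7-oxo-5α-decalin-9β-carboxylate
Product: 12 methyl 3β-(TBSO)-4,4,8,10β-tetramethyl-7-(trifluoromethylsulfonyloxy)-5α-decal-7-ene-9β-carboxylate
Conditions: Tf2O (1.3 equiv), 2,6-di-tert-butyl-4-methylpyridine (1.6 equiv), CH2Cl2, 0 °C → rt
Reagents that add atoms: trifluoromethanesulfonic anhydride, O=S(=O)(OS(=O)(=O)C(F)(F)F)C(F)(F)F
Why: Triflation of the ketone oxygen and loss of the axial C8 proton from the oxocarbenium ion give the more substituted C7=C8 enol triflate (thermodynamic enol triflate formation), favoured because a C6=C7 bond would lie next to the trans ring fusion and the axial C6 proton is buried between the 4β and 10β methyl groups; the C8 stereocentre is deliberately erased and C9 is untouched.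

Step 8
Reactants: 12 methyl 3β-(TBSO)-4,4,8,10β-tetramethyl-7-(trifluoromethylsulfonyloxy)-5α-decal-7-ene-9β-carboxylate
Product: 13 methyl 3β-(TBSO)-4,4,8,10β-tetramethyl-5α-decal-7-ene-9β-carboxylate
Conditions: Pd(OAc)2 (5 mol %), PPh3 (10 mol %), n-Bu3N (3 equiv), HCO2H (2 equiv), DMF, 60 °C
Reagents that add atoms: none
Why: In this palladium-catalysed formate reduction of an enol triflate, oxidative addition to zerovalent palladium, exchange of triflate for formate, loss of CO2 and reductive elimination replace C7–OTf by C7–H with the double bond fixed at C7=C8, under conditions too weakly basic to move it into conjugation with the ester or to epimerise C9.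

Step 9
Reactants: 13 methyl 3β-(TBSO)-4,4,8,10β-tetramethyl-5α-decal-7-ene-9β-carboxylate
Product: 14 [3β-(TBSO)-4,4,8,10β-tetramethyl-5α-decal-7-en-9β-yl]methanol
Conditions: LiAlH4, Et2O, 0 °C
Reagents that add atoms: none
Why: Hydride reduction of the ester to the primary alcohol is faster at low temperature than deprotonation at the allylic C9 and leaves the trisubstituted alkene and the silyl ether alone.

Step 10
Reactants: 14 [3β-(TBSO)-4,4,8,10β-tetramethyl-5α-decal-7-en-9β-yl]methanol
Product: 15 5-{[3β-(TBSO)-4,4,8,10β-tetramethyl-5α-decal-7-en-9β-yl]methylthio}-1-phenyl-1H-tetrazole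
Conditions: 1-phenyl-1H-tetrazole-5-thiol, PPh3, DIAD, THF, 0 °C → rt
Reagents that add atoms: 1-phenyl-1H-tetrazole-5-thiol, Sc1nnnn1-c1ccccc1
Why: In this Mitsunobu thioetherification the primary alcohol is activated as its oxyphosphonium salt and displaced by the acidic thiol in an SN2 step at C11 that involves no stereocentre.

Step 11
Reactants: 15 5-{[3β-(TBSO)-4,4,8,10β-tetramethyl-5α-decal-7-en-9β-yl]methylthio}-1-phenyl-1H-tetrazole
Product: 16 5-{[3β-(TBSO)-4,4,8,10β-tetramethyl-5α-decal-7-en-9β-yl]methylsulfonyl}-1-phenyl-1H-tetrazole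
Conditions: (NH4)6Mo7O24·4H2O (10 mol %), 30% H2O2, EtOH, 0 °C → rt
Reagents that add atoms: hydrogen peroxide, OO
Why: Peroxomolybdate-catalysed oxidation takes the sulfide through the sulfoxide to the sulfone (sulfide oxidation) and, unlike a peracid, should not epoxidise the hindered trisubstituted C7=C8 bond.

Step 12
Reactants: 11 methyl 3β-(TBSO)-4,4,8α,10β-tetramethyl-7-oxo-5α-decalin-9β-carboxylate
Product: 18 methyl 3β-(TBSO)-4,4,8α,10β-tetramethyl-5α-decalin-9β-carboxylate, via tosylhydrazone 17 (not isolated)
Conditions: TsNHNH2, EtOH, 60 °C; evaporate; catecholborane, CHCl3, 0 °C; then NaOAc·3H2O, 60 °C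
Reagents that add atoms: none
Why: The ketone condenses with tosylhydrazide and the tosylhydrazone is reduced by catecholborane at the C=N carbon, after which acetate-induced loss of sulfinate and N2 leaves a CH2 group at C7′ (Caglioti-type deoxygenation in its catecholborane form), conditions that spare the ester, the silyl ether and the equatorial C8′ and C9′ substituents.

Step 13
Reactants: 18 methyl 3β-(TBSO)-4,4,8α,10β-tetramethyl-5α-decalin-9β-carboxylate
Product: 19 [3β-(TBSO)-4,4,8α,10β-tetramethyl-5α-decalin-9β-yl]methanol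
Conditions: LiAlH4, Et2O, 0 °C → rt
Reagents that add atoms: none
Why: Hydride reduction converts the hindered ester into the primary alcohol without touching any stereocentre.

Step 14
Reactants: 19 [3β-(TBSO)-4,4,8α,10β-tetramethyl-5α-decalin-9β-yl]methanol
Product: 20 3β-(TBSO)-4,4,8α,10β-tetramethyl-5α-decalin-9β-carbaldehyde
Conditions: Dess–Martin periodinane, CH2Cl2, 0 °C → rt
Reagents that add atoms: none
Why: Dess–Martin oxidation gives the aldehyde under near-neutral conditions, and the 9′β (equatorial) configuration next to the new carbonyl is in any case the thermodynamically preferred one.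

Step 15
Reactants: 16 5-{[3β-(TBSO)-4,4,8,10β-tetramethyl-5α-decal-7-en-9β-yl]methylsulfonyl}-1-phenyl-1H-tetrazole; 20 3β-(TBSO)-4,4,8α,10β-tetramethyl-5α-decalin-9β-carbaldehyde
Product: 21 (11E)-11,12-didehydro-3,3′-bis-O-TBS derivative of the target
Conditions: 16, KN(SiMe3)2, THF, −78 °C; then 20, −78 °C → rt
Reagents that add atoms: none
Why: In this Julia–Kocienski olefination the sulfonyl carbanion adds to the aldehyde, the alkoxide takes over the tetrazole from sulfur (Smiles rearrangement) and elimination of SO2 and tetrazolate forms the C11=C12 bond, whose geometry (E expected) does not matter because it is reduced next; no stereocentre is formed, and the only epimerisable centre, C9′ of the aldehyde, already has its preferred equatorial configuration.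

Step 16
Reactants: 21 (11E)-11,12-didehydro-3,3′-bis-O-TBS derivative of the target
Product: 22 3,3′-bis-O-TBS ether of the target
Conditions: TsNHNH2 (excess, in portions), NaOAc, DME/H2O, 85 °C
Reagents that add atoms: none
Why: Diimide generated in the flask transfers H2 in a concerted syn fashion to the 1,2-disubstituted C11=C12 bond much faster than to the hindered trisubstituted C7=C8 bond (diimide reduction), and being metal-free it cannot isomerise the skipped diene.

Step 17
Reactants: 22 3,3′-bis-O-TBS ether of the target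
Product: 23 CNP0194061.1 (the 3β,3′β-diol)
Conditions: Bu4NF (excess), THF, 60 °C
Reagents that add atoms: none
Why: Fluoride cleaves both hindered secondary silyl ethers (desilylation driven by the Si–F bond) under non-acidic conditions that leave the C7=C8 alkene in place.

Compound list
1 | methyl geranate | COC(=O)/C=C(\C)CCC=C(C)C | starting material
2 | methyl (2E)-5-(5,5-dimethyl-1,2,4-trioxolan-3-yl)-3-methylpent-2-enoate (ozonide, either configuration at the acetal carbon) | COC(=O)/C=C(\C)CCC1OOC(C)(C)O1 | intermediate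
3 | methyl (2E)-3-methyl-6-oxohex-2-enoate | COC(=O)/C=C(\C)CCC=O | intermediate
4 | 3-methylbuta-1,2-diene | CC(C)=C=C | starting material
5 | methyl (2E,6S)-6-hydroxy-3,7,7-trimethylnona-2,8-dienoate | COC(=O)/C=C(\C)CC[C@H](O)C(C)(C)C=C | intermediate
6 | pent-1-en-3-one | CCC(=O)C=C | starting material
7 | methyl (2E,6S,8E)-6-hydroxy-3,7,7-trimethyl-10-oxododeca-2,8-dienoate | COC(=O)/C=C(\C)CC[C@H](O)C(C)(C)/C=C/C(=O)CC | intermediate
8 | methyl (2E,6S,8E,10Z)-6,10-bis(TBSO)-3,7,7-trimethyldodeca-2,8,10-trienoate | COC(=O)/C=C(\C)CC[C@H](O[Si](C)(C)C(C)(C)C)C(C)(C)/C=C/C(O[Si](C)(C)C(C)(C)C)=C/C | intermediate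
9 | methyl 3β,7-bis(TBSO)-4,4,8β,10β-tetramethyl-5α-decal-6-ene-9β-carboxylate | COC(=O)[C@H]1[C@@H](C)C(O[Si](C)(C)C(C)(C)C)=C[C@H]2C(C)(C)[C@@H](O[Si](C)(C)C(C)(C)C)CC[C@]12C | intermediate
10 | methyl 3β-(TBSO)-4,4,8β,10β-tetramethyl-7-oxo-5α-decalin-9β-carboxylate | COC(=O)[C@H]1[C@@H](C)C(=O)C[C@H]2C(C)(C)[C@@H](O[Si](C)(C)C(C)(C)C)CC[C@]12C | intermediate
11 | methyl 3β-(TBSO)-4,4,8α,10β-tetramethyl-7-oxo-5α-decalin-9β-carboxylate | COC(=O)[C@H]1[C@H](C)C(=O)C[C@H]2C(C)(C)[C@@H](O[Si](C)(C)C(C)(C)C)CC[C@]12C | intermediate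
12 | methyl 3β-(TBSO)-4,4,8,10β-tetramethyl-7-(trifluoromethylsulfonyloxy)-5α-decal-7-ene-9β-carboxylate | COC(=O)[C@H]1C(C)=C(OS(=O)(=O)C(F)(F)F)C[C@H]2C(C)(C)[C@@H](O[Si](C)(C)C(C)(C)C)CC[C@]12C | intermediate
13 | methyl 3β-(TBSO)-4,4,8,10β-tetramethyl-5α-decal-7-ene-9β-carboxylate | COC(=O)[C@H]1C(C)=CC[C@H]2C(C)(C)[C@@H](O[Si](C)(C)C(C)(C)C)CC[C@]12C | intermediate
14 | [3β-(TBSO)-4,4,8,10β-tetramethyl-5α-decal-7-en-9β-yl]methanol | OC[C@H]1C(C)=CC[C@H]2C(C)(C)[C@@H](O[Si](C)(C)C(C)(C)C)CC[C@]12C | intermediate
15 | 5-{[3β-(TBSO)-4,4,8,10β-tetramethyl-5α-decal-7-en-9β-yl]methylthio}-1-phenyl-1H-tetrazole | C(Sc1nnnn1-c1ccccc1)[C@H]1C(C)=CC[C@H]2C(C)(C)[C@@H](O[Si](C)(C)C(C)(C)C)CC[C@]12C | intermediate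
16 | 5-{[3β-(TBSO)-4,4,8,10β-tetramethyl-5α-decal-7-en-9β-yl]methylsulfonyl}-1-phenyl-1H-tetrazole | O=S(=O)(C[C@H]1C(C)=CC[C@H]2C(C)(C)[C@@H](O[Si](C)(C)C(C)(C)C)CC[C@]12C)c1nnnn1-c1ccccc1 | intermediate
17 | tosylhydrazone of 11 at C7′ | COC(=O)[C@H]1[C@H](C)C(=NNS(=O)(=O)c3ccc(C)cc3)C[C@H]2C(C)(C)[C@@H](O[Si](C)(C)C(C)(C)C)CC[C@]12C | intermediate
18 | methyl 3β-(TBSO)-4,4,8α,10β-tetramethyl-5α-decalin-9β-carboxylate | COC(=O)[C@H]1[C@H](C)CC[C@H]2C(C)(C)[C@@H](O[Si](C)(C)C(C)(C)C)CC[C@]12C | intermediate
19 | [3β-(TBSO)-4,4,8α,10β-tetramethyl-5α-decalin-9β-yl]methanol | OC[C@H]1[C@H](C)CC[C@H]2C(C)(C)[C@@H](O[Si](C)(C)C(C)(C)C)CC[C@]12C | intermediate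
20 | 3β-(TBSO)-4,4,8α,10β-tetramethyl-5α-decalin-9β-carbaldehyde | O=C[C@H]1[C@H](C)CC[C@H]2C(C)(C)[C@@H](O[Si](C)(C)C(C)(C)C)CC[C@]12C | intermediate
21 | (11E)-11,12-didehydro-3,3′-bis-O-TBS derivative of the target | CC1=CC[C@H]2C(C)(C)[C@@H](O[Si](C)(C)C(C)(C)C)CC[C@]2(C)[C@H]1/C=C/[C@H]1[C@H](C)CC[C@H]2C(C)(C)[C@@H](O[Si](C)(C)C(C)(C)C)CC[C@]12C | intermediate
22 | 3,3′-bis-O-TBS ether of the target | CC1=CC[C@H]2C(C)(C)[C@@H](O[Si](C)(C)C(C)(C)C)CC[C@]2(C)[C@H]1CC[C@H]1[C@H](C)CC[C@H]2C(C)(C)[C@@H](O[Si](C)(C)C(C)(C)C)CC[C@]12C | intermediate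
23 | CNP0194061.1 | CC1=CC[C@H]2C(C)(C)[C@@H](O)CC[C@]2(C)[C@H]1CC[C@H]1[C@H](C)CC[C@H]2C(C)(C)[C@@H](O)CC[C@]12C | target

Total step count: 17. Longest linear sequence: 14 steps (steps 1–11 and 15–17); the right-half branch (steps 12–14) leaves the common ketone 11.

Steps most likely to fail

Step 5. The cycloaddition may be too slow, so that the dienol ether isomerises or loses silicon first, or it may close through the endo-tether transition state (cis fusion) or on the wrong diene face. The fallback sets out from 7 and comes back at 11, making the two ring bonds one after the other. SmI2 (THF/MeOH, −78 °C) joins the enone β-carbon C5′ to the enoate β-carbon C10′ in a 6-exo reductive cyclisation. This gives ring A′ as methyl 2-[4-hydroxy-1,3,3-trimethyl-2-(2-oxobutyl)cyclohexyl]acetate F1, with the two side chains trans. Silylation (TBSOTf, 2,6-lutidine) gives its TBS ether F2. Double deprotonation with LiN(i-Pr)2 (2.2 equiv) and oxidation of the bis-enolate with Fe(acac)3 then join C8′ and C9′ (intramolecular oxidative enolate coupling, ring B′). NaOMe/MeOH as in step 6 brings the C8′/C9′ epimers 10 and 11 to ketone 11.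

Step 3. Metathesis at the vinyl group next to the quaternary carbon may be sluggish, so that catalyst decay and homodimerisation of the enone take over. The fallback sets out from 5 and comes back at 8. The carbinol is silylated (TBSOTf, 2,6-lutidine) to methyl (2E,6S)-6-(TBSO)-3,7,7-trimethylnona-2,8-dienoate F3. Lemieux–Johnson cleavage (OsO4 cat., NaIO4, 2,6-lutidine, dioxane/H2O) of the vinyl group, which is far more reactive than the conjugated enoate, gives methyl (2E,6S)-6-(TBSO)-3,7,7-trimethyl-8-oxooct-2-enoate F4. A Wittig reaction with 1-(triphenylphosphoranylidene)butan-2-one (toluene, 90 °C) gives methyl (2E,6S,8E)-6-(TBSO)-3,7,7-trimethyl-10-oxododeca-2,8-dienoate F5, and TBSOTf/Et3N then forms the dienol ether 8.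

Step 15. Addition of the hindered sulfonyl carbanion to the hindered aldehyde may be slow, so that retro-addition or enolisation of the aldehyde prevails. The fallback sets out from 14 and 20 and comes back at 22. Alcohol 14 is converted (I2, PPh3, imidazole, toluene, 80 °C) into 3β-(TBSO)-9β-(iodomethyl)-4,4,8,10β-tetramethyl-5α-decal-7-ene F6. Iodine–lithium exchange (t-BuLi, Et2O/pentane, −78 °C) gives the primary alkyllithium F7, which adds to aldehyde 20 to give the C12 carbinol F8 (either epimer). Its S-methyl xanthate F9 (NaH, CS2, MeI) is reduced under Barton–McCombie conditions (Bu3SnH, AIBN, toluene, 100 °C) to 22.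

Further compounds
F1 | step 5 | methyl 2-[4-hydroxy-1,3,3-trimethyl-2-(2-oxobutyl)cyclohexyl]acetate (configuration of 11 at C3′, C5′, C10′) | COC(=O)C[C@@]1(C)CC[C@H](O)C(C)(C)[C@@H]1CC(=O)CC
F2 | step 5 | TBS ether of F1 | COC(=O)C[C@@]1(C)CC[C@H](O[Si](C)(C)C(C)(C)C)C(C)(C)[C@@H]1CC(=O)CC
F3 | step 3 | methyl (2E,6S)-6-(TBSO)-3,7,7-trimethylnona-2,8-dienoate | COC(=O)/C=C(\C)CC[C@H](O[Si](C)(C)C(C)(C)C)C(C)(C)C=C
F4 | step 3 | methyl (2E,6S)-6-(TBSO)-3,7,7-trimethyl-8-oxooct-2-enoate | COC(=O)/C=C(\C)CC[C@H](O[Si](C)(C)C(C)(C)C)C(C)(C)C=O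
F5 | step 3 | methyl (2E,6S,8E)-6-(TBSO)-3,7,7-trimethyl-10-oxododeca-2,8-dienoate | COC(=O)/C=C(\C)CC[C@H](O[Si](C)(C)C(C)(C)C)C(C)(C)/C=C/C(=O)CC
F6 | step 15 | 3β-(TBSO)-9β-(iodomethyl)-4,4,8,10β-tetramethyl-5α-decal-7-ene | IC[C@H]1C(C)=CC[C@H]2C(C)(C)[C@@H](O[Si](C)(C)C(C)(C)C)CC[C@]12C
F7 | step 15 | {[3β-(TBSO)-4,4,8,10β-tetramethyl-5α-decal-7-en-9β-yl]methyl}lithium | [Li]C[C@H]1C(C)=CC[C@H]2C(C)(C)[C@@H](O[Si](C)(C)C(C)(C)C)CC[C@]12C
F8 | step 15 | 12-hydroxy derivative of 22 (either C12 epimer) | CC1=CC[C@H]2C(C)(C)[C@@H](O[Si](C)(C)C(C)(C)C)CC[C@]2(C)[C@H]1CC(O)[C@H]1[C@H](C)CC[C@H]2C(C)(C)[C@@H](O[Si](C)(C)C(C)(C)C)CC[C@]12C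
F9 | step 15 | O-C12 S-methyl xanthate of F8 | CC1=CC[C@H]2C(C)(C)[C@@H](O[Si](C)(C)C(C)(C)C)CC[C@]2(C)[C@H]1CC(OC(=S)SC)[C@H]1[C@H](C)CC[C@H]2C(C)(C)[C@@H](O[Si](C)(C)C(C)(C)C)CC[C@]12C
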